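- I close the books on the solid substrate, the limiting reagent, in percent of its charge; the teal run reads 0 % of it at 5.00 d.

the same everywhere: solid substrate 39 mM; gas 18 mM (held)
- grey: first nucleophile 16 mM; run made earlier
- teal: first nucleophile 62 mM; run made earlier
- flask: first nucleophile 31.2 mM; time 10 d

| run | time / d | target / % | solvolysis product / % | solid substrate / % |
|---|---|---|---|---|
| grey | 1.04 | 0 | 29.4 | 64.1 |
| grey | 3.00 | 2.4 | 86.1 | 0.5 |
| grey | 5.00 | 1.1 | 88.0 | 0 |
| grey | 8.00 | 4.1 | 88.5 | 2.7 |
| teal | 1.04 | 1.2 | 27.4 | 64.3 |
| teal | 3.00 | 6.2 | 84.1 | 0.4 |
| teal | 5.00 | 7.4 | 84.2 | 0 |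
| teal | 8.00 | 6.2 | 83.4 | 0.4 |

(each reading ± 1 percentage point)

- solid, in amounts per volume of the solution: solid substrate
- at the start none of the gas is in solution
- at the start none of the solid substrate is in solution

1. target at 10 d, in percent of the solid substrate charged
2. solvolysis product at 10 d, in percent of the solid substrate charged
3. amount of target if the flask were left three thousand times as long, in percent of the solid substrate charged

- From 3.00 d on, target and solvolysis product stay level within the scatter in both runs, so I average those readings: together they hold 90.3 %.
- The third entry, 9.72 %, is unaccounted for at 16 mM and at 62 mM of first nucleophile alike, so I book it as a fixed side loss.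
- The pool splits by the capture ratio s, a selectivity factor: target over solvolysis product, per unit of c(first nucleophile); the teal run reads target over solvolysis product as 0.0787, so s reads 0.00127 mM⁻¹.
- In logarithms the teal ratio is −1.10, and going to this flask adds −0.298, giving −1.40, a ratio of 0.0396.
- The same step to the grey run predicts −1.69, and that run reads −1.54; I keep the teal value, whose target readings stand further above the scatter of 1 percentage point than the grey ones.
- My books for this flask close at 3.44 % target and 86.9 % solvolysis product, and with no entry of the earlier runs moving beyond the scatter after 3.00 d I book the same target for the long wait.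
- The forecast, “roughly proportional to nucleophile”, gives 3.6 %, 86.3 % and 3.7 %, more target and less solvolysis product than mine.
- The flask gives 3.89 %, 86.3 % and 3.89 %.

    gas ⇌ second nucleophile, rate k1*(csat - [second nucleophile]) (kL = 0.0130 min⁻¹)
    intermediate → solvolysis product (k = 8.10 min⁻¹)
    starting material → intermediate (k = 0.0710 min⁻¹)
    first nucleophile + intermediate → target (k = 12.0 M⁻¹ min⁻¹)
    second nucleophile ⇌ dormant form (K = 0.750, k = 0.0280 min⁻¹)
    solid substrate ⇌ starting material, rate k6*(cs6 - [starting material]) while solid is left; crystals form when [starting material] > cs6 (solubility = 1.60 mM, k = 0.00620 min⁻¹)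
    second nucleophile + intermediate → other capture product (k = 53.0 M⁻¹ min⁻¹)

- In this flask the intermediate goes to solvolysis product at 8.1 min⁻¹ and, at the charged c(first nucleophile), to target at a pseudo-first-order 0.374 min⁻¹, a ratio of 0.0462. The flask holds target over solvolysis product at 0.0451. Applied to its 86.3 %, s gives 3.42 % target against 3.89 %. The same flask read at 2.5 d, with 16 % of the solid substrate still there, holds 72.4 % solvolysis product, so s gives 2.87 % target, and it holds 3.28 %.

All runs were computed with constants of no real substance, noise included.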